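**Remark on the chemistry (assumption):** Atoms are numbered as in ent-kaurane (C1–C20; there is no C9–C10 bond). For the two catalytic asymmetric steps the antipode of the ligand or catalyst is taken to be the one that gives the stated configuration; it would be fixed from the established stereochemical models, because the sense of induction cannot be derived on paper for these exact substrates. "LacOH" stands for the (3R,3aS,4R,7aR)-4-hydroxy-4,7a-dimethyl-1-oxooctahydro-2-benzofuran-3-yl group (the lactone half attached through C6) and "LacTES" for its C10 triethylsilyl ether.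

## Analysis of the target

Target 29 is a 9,10-seco-kaurane diterpenoid whose two ring systems are joined only by the methylene C7. One half is a cyclohexane (C1–C5, C10) cis-fused at C4–C5 to a γ-lactone (carbonyl C19 on quaternary C4, ring oxygen on C6) and carrying a tertiary carbinol at C10 (methyl C20). The other half is a bicyclo[3.2.1]oct-3-en-2-one with bridgeheads C8 and C13, the enone C9/C11=C12, the one-carbon bridge C14 and the two-carbon bridge C15(OAc)–C16(=C17H2).

The lactone half holds four stereocentres (4R, 5S, 6R, 10R): methyl C18 and H5 are cis, H5 and H6 are trans so that C7 lies on the convex face, and the C10 hydroxyl is on the face of H5, trans to C6 and C19. The bicycle holds three (8R, 13S, 15R), with the acetate endo, on the side of the enone bridge. Because C7 insulates the halves, no relay of stereochemistry between them can be counted on, so each half must be set in the absolute sense.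

Sensitive groups are the enone, the α-methylene allylic acetate, the base-labile acetate and lactone, and the dehydratable tertiary alcohol. At the C10 ketone stage C5 is epimerisable and the lactone oxygen on C6 is β to the carbonyl. The difficulty lies in two quaternary carbons (C4, C8) and the contiguous triad C4–C5–C6.

The strategy rests on one feature: with C10 as a ketone, C4 is the β-carbon of an enone and C5 its enolate carbon. A methyl nucleophile at C4 and an aldehyde at C5 then form C4–C18 and C5–C6 in one operation, and the C6 alkoxide is placed 1,4 to the ester carbon C19, ready to lactonise.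

## Retrosynthetic reasoning

**Oxidation levels at C9 and C15 (29 back to 24).** The C9 enone is taken back to allylic alcohol 28 and its bis-silyl ether 27, the acetate to alcohol 26, and 26 to enone 25 and its precursor 24. No skeletal bond is cut. Keeping C9 as a silyl ether means C15 is the only ketone when its configuration is set by reduction, and the silyl ether under the endo face helps direct that reduction.

**C15–C16 (24 to 23, then 21).** The two-carbon bridge is cut between C15 and C16. This is the one ring bond whose cleavage leaves a monocyclic cyclohexene with two stable termini, an aldehyde on C8 and an alkenyl iodide on C13, and it brings the C15 oxygen in as a carbonyl. The forward chromium-mediated addition has to bridge the cis-1,3 positions C8 and C13. The alkenyl iodide 23 comes from the terminal alkyne of 21 through borane 22.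

**C8–C9 and C13–C14 (21 to 17 and 20).** The cyclohexene is cut into enal 17 (C8=C14, formyl C15) and silyloxy dienyne 20 (C9, C11, C12, C13, C16, C17). A Diels–Alder reaction is the only single step that builds the quaternary C8 together with C13. The C9 oxygen directs the regiochemistry and is the latent ketone, and the endo rule places the formyl and ethynyl groups cis, as the later ring closure demands. The forward reaction must choose the C8 face under catalyst control, since the lactone centres are too remote to do so.

**Dienyne (20 to 19 to 18).** C16–C17 is cut: the alkyne carbon C17 is added to the aldehyde of dienal 19, which is the O-silyl derivative of the five-carbon enolate 18. The all-trans geometry of 18 fixes the 1E,3E diene.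

**C8=C14 and the arm (17 to 13).** The methylene C14 is removed from 17 (via 16) to give aldehyde 15, which comes from diol 14 and silyl ether 13. The forward α-methylenation has to add one carbon to C8 without touching the lactone.

**C10 carbinol (13 to 10).** The C10–O bond is cut to alkene 11 (through hydroperoxide 12), and C10=C20 to ketone 10. Direct methyl addition to 10 is set aside because a reagent enters C10 from the convex face: the incoming atom must therefore be oxygen, not carbon.

**C19–O (10 to 9).** The lactone is opened to hydroxy ester 9. The forward closure also filters the stereoisomers, since only a C6 hydroxyl cis to the ester can reach C19.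

**C4–C18 and C5–C6 (9 to 4, 5 and 3).** Both bonds are cut at once: conjugate methylation of enone 4 by 5 gives enolate 6, which is passed on through 7 to zirconium enolate 8 and added to aldehyde 3. This sets C4, C5 and C6 from achiral materials and is the key step.

**Aldehyde (3 to 2 to 1).** Aldehyde 3 is traced to the monosilyl ether 2 of diol 1.

## Alternatives that were turned down

**Alternative 1:** 1,2-vinyl shift from a bicyclo[2.2.2]octane.
- Disconnection: C13–C16 of the bicyclo[3.2.1]octenone is traced back to C12–C16 of the bicyclo[2.2.2]octanone mesylate A2.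
- Forward key step: ionisation at C13 with the C16=C17 π bond anti to the leaving group moves C16 from C12 to C13, and loss of H11 from the C12 cation gives the enone A1.
- For: the shift is stereospecific and delivers enone, exocyclic methylene and both bridgeheads at once. On the enone it is stronger than the chosen route, which needs steps 19 and 20 to unveil it.
- Against: A1 has no oxygen at C15. It would have to be introduced by allylic oxidation next to quaternary C8, and an ene-type oxidant would deliver oxygen from the open exo face, the 15-epimer, so an oxidation–reduction pair is needed anyway. The leaving group must be anti to C12–C16 and not to C12–C11, so A2 needs a defined C13 centre and a bridgehead C8 that already carries the lactone arm, again set absolutely against the lactone. Cationic conditions also threaten the tertiary C10 alcohol.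
- Comparison: the chosen strategy brings C15 in as the formyl carbon of the dienophile, so its oxygen is present from the start; the price is a longer endgame.

**Alternative 2:** manganese radical tandem.
- Disconnection: C8–C14 and C13–C16, back to the acyclic β-keto ester A4.
- Forward key step: one-electron oxidation by a trivalent manganese oxidant in an alcohol solvent gives the C8 radical, which closes 6-endo onto the alkene and then 5-exo-dig onto the alkyne to give A3.
- For: one step makes both rings, the quaternary C8 and the exocyclic methylene, with the C15 oxygen already in place. For the bicycle it is clearly stronger in step economy than steps 13–17 of the chosen route.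
- Against: A3 carries a methyl ester on C8 where 29 has the methylene C7, and a saturated C11–C12 bond, so homologation and dehydrogenation follow. The C15 centre in the chain must control the face of the planar C8 radical, and the endo C15–O relationship is not assured. Above all, the lactone half must be attached afterwards, and the C10 ketone would then have to be methylenated and hydrated in the presence of the C9 ketone and of C16=C17, a second 1,1-disubstituted alkene that reacts in the same radical hydration.
- Comparison: the chosen strategy finishes the C10 carbinol before any other alkene or ketone exists.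

**Alternative 3:** catalytic Diels–Alder union as the organising step.
- Disconnection: C8–C9 and C13–C14, back to enal A6 and dienyne A7.
- Forward key step: cycloaddition under a chiral boron Lewis acid gives A5.
- For: it is convergent, builds the quaternary C8, and its endo rule gives the cis formyl/alkynyl pair. On these points it is as strong as anything available, and the chosen route does not compete with it: step 13 is this cycloaddition, run on 17 and 20. A5 differs from 21 only in the silyl groups (the terminal alkyne of 20 saves a desilylation; the triethylsilyl ether at C10 is chosen to survive the hydroiodination).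
- Against, as the organising idea: it starts from A6 and so presupposes all four lactone stereocentres, including quaternary C4 and the contiguous triad, without saying how they arise.
- Comparison: the chosen strategy supplies that origin, three stereocentres and two skeletal bonds from achiral 4, 5 and 3 in one flask.

Key step: step 3

## Route

Step 1
Reactants: 1 butane-1,4-diol
Product: 2 4-(tert-butyldiphenylsilyloxy)butan-1-ol
Conditions: TBDPSCl (1 equiv), 1 (5 equiv), imidazole, DMF, 0 °C → rt
Reagents that add atoms: tert-butyl(chloro)diphenylsilane, CC(C)(C)[Si](Cl)(c1ccccc1)c1ccccc1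
Why: Silyl ether formation on a symmetric diol used in excess, so that the chloride reacts once; no stereocentre.

Step 2
Reactants: 2 4-(tert-butyldiphenylsilyloxy)butan-1-ol
Product: 3 4-(tert-butyldiphenylsilyloxy)butanal
Conditions: TEMPO (10 mol %), PhI(OAc)2, CH2Cl2, rt
Reagents that add atoms: none
Why: Oxoammonium (TEMPO) oxidation of a primary alcohol stops at the aldehyde in the absence of water; the silyl ether is inert.

Step 3
Reactants: 4 ethyl 3-oxocyclohex-1-ene-1-carboxylate; 5 trimethylaluminium; 3 4-(tert-butyldiphenylsilyloxy)butanal
Product: 9 ethyl (1R,2S)-2-[(1R)-4-(tert-butyldiphenylsilyloxy)-1-hydroxybutyl]-1-methyl-3-oxocyclohexane-1-carboxylate, via dimethylaluminium enolate 6 (not isolated), via lithium trimethylaluminate enolate 7 (not isolated), via chlorozirconocene enolate 8 (not isolated)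
Conditions: Cu(OTf)2 (5 mol %), chiral sulfonate-bearing imidazolinium salt (carbene precursor, 6 mol %), AlMe3 (1.3 equiv), THF, −78 °C; MeLi, −78 °C; Cp2ZrCl2, −78 → −40 °C; 3, −78 °C; aq. potassium sodium tartrate
Reagents that add atoms: trimethylaluminium 5, C[Al](C)C
Why: Transmetalation from AlMe3 to the copper–carbene complex gives a chiral methylcopper species that adds methyl to C4 of enone 4 in a 1,4 sense (π-complex, oxidative addition at the β-carbon, reductive elimination), with the ligand antipode chosen so that methyl enters the Si face of C4 (4R); the closest known reaction type is the copper/N-heterocyclic-carbene-catalysed conjugate addition of trialkylaluminium reagents to β-substituted cyclohexenones, β-carboalkoxy enones included, with trapping of the aluminium enolate. The addition leaves enolate 6 with its double bond only between C5 and C10, a regiochemistry that deprotonation of the saturated ketone would not give. MeLi turns the sluggish 6 into aluminate 7, which hands the enolate oxygen to Cp2ZrCl2 with loss of LiCl to give 8; zirconium enolates add to aldehydes through a closed transition state that gives the syn aldol whatever the enolate geometry, here the 5S,6R pair that becomes trans H5/H6 in the lactone. Aldehyde 3 should enter C5 on the face cis to the ester, because the forming bond prefers to lie anti to the better σ-donor at C4, the C4–CH3 bond, and not anti to the electron-poor C4–C19 bond. No ring is closed in this step. The step needs 1,4- over 1,2-methyl transfer (secured by copper catalysis at −78 °C), enolate addition over methyl transfer to the aldehyde (secured by complete exchange to zirconium before 3 is added) and face selectivity at C5, which is the least secure of the three; adducts with C6 trans to the ester cannot lactonise directly and are removed in step 4.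

Step 4
Reactants: 9 ethyl (1R,2S)-2-[(1R)-4-(tert-butyldiphenylsilyloxy)-1-hydroxybutyl]-1-methyl-3-oxocyclohexane-1-carboxylate
Product: 10 (3R,3aS,7aR)-3-[3-(tert-butyldiphenylsilyloxy)propyl]-7a-methylhexahydro-2-benzofuran-1,4-dione
Conditions: TsOH·H2O (10 mol %), PhMe, 60 °C
Reagents that add atoms: none
Why: Acid-catalysed intramolecular transesterification (5-exo-trig acyl substitution) of the γ-hydroxy ester; only a C6 hydroxyl cis to the ester can close, which gives the cis-fused lactone, locks C5 (S) and places C7 on the convex face; the silyl ether and the ketone tolerate catalytic acid.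

Step 5
Reactants: 10 (3R,3aS,7aR)-3-[3-(tert-butyldiphenylsilyloxy)propyl]-7a-methylhexahydro-2-benzofuran-1,4-dione
Product: 11 (3R,3aS,7aR)-3-[3-(tert-butyldiphenylsilyloxy)propyl]-7a-methyl-4-methylidenehexahydro-2-benzofuran-1(3H)-one
Conditions: Zn, CH2Br2, TiCl4, THF/CH2Cl2, 0 °C → rt
Reagents that add atoms: dibromomethane, BrCBr
Why: Takai–Lombardo methylenation with the non-basic zinc/titanium gem-dimetallic reagent converts the hindered C10 ketone into the alkene without enolising C5, which under a basic Wittig ylide would expel the lactone oxygen on C6 (β-acyloxy elimination); the lactone carbonyl on quaternary C4 does not react.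

Step 6
Reactants: 11 (3R,3aS,7aR)-3-[3-(tert-butyldiphenylsilyloxy)propyl]-7a-methyl-4-methylidenehexahydro-2-benzofuran-1(3H)-one
Product: 13 (3R,3aS,4R,7aR)-3-[3-(tert-butyldiphenylsilyloxy)propyl]-4-hydroxy-4,7a-dimethylhexahydro-2-benzofuran-1(3H)-one, via tertiary hydroperoxide 12 (not isolated)
Conditions: Co(acac)2 (20 mol %), PhSiH3, O2 (1 atm), THF, rt; then PPh3
Reagents that add atoms: dioxygen, O=O
Why: Mukaiyama hydration: hydrogen-atom transfer from a cobalt hydride to the CH2 terminus gives the tertiary C10 radical (Markovnikov), which should be trapped by O2 on the convex face of the cis-fused bicycle, the face of H5 and away from the axial lactone carbonyl C19, so that oxygen ends trans to C6 and C19 (10R); PPh3 reduces hydroperoxide 12 to the alcohol.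

Step 7
Reactants: 13 (3R,3aS,4R,7aR)-3-[3-(tert-butyldiphenylsilyloxy)propyl]-4-hydroxy-4,7a-dimethylhexahydro-2-benzofuran-1(3H)-one
Product: 14 (3R,3aS,4R,7aR)-4-hydroxy-3-(3-hydroxypropyl)-4,7a-dimethylhexahydro-2-benzofuran-1(3H)-one
Conditions: Bu4NF, AcOH, THF, rt
Reagents that add atoms: none
Why: Fluoride cleavage of the primary silyl ether; acetic acid buffers the alkoxide so that the lactone and the tertiary alcohol are untouched.

Step 8
Reactants: 14 (3R,3aS,4R,7aR)-4-hydroxy-3-(3-hydroxypropyl)-4,7a-dimethylhexahydro-2-benzofuran-1(3H)-one
Product: 15 3-(LacOH)propanal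
Conditions: TEMPO (10 mol %), PhI(OAc)2, CH2Cl2, rt
Reagents that add atoms: none
Why: Oxoammonium oxidation of the primary alcohol to the aldehyde; the tertiary C10 alcohol cannot be oxidised and a lactol with it would be seven-membered.

Step 9
Reactants: 15 3-(LacOH)propanal
Product: 16 2-[(LacOH)methyl]prop-2-enal
Conditions: 37% aq. HCHO, pyrrolidine (10 mol %), EtCO2H (10 mol %), i-PrOH, 45 °C
Reagents that add atoms: formaldehyde, C=O
Why: Amine-catalysed α-methylenation (Mannich condensation of the enamine of 15 with formaldehyde, then β-elimination of the amine) places C14 on C8; C7 is only cross-conjugated to the carbonyl and is not acidified, so the lactone oxygen on C6 is not eliminated.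

Step 10
Reactants: 16 2-[(LacOH)methyl]prop-2-enal
Product: 17 2-[(LacTES)methyl]prop-2-enal
Conditions: Et3SiOTf, 2,6-lutidine, CH2Cl2, −78 → 0 °C
Reagents that add atoms: triethylsilyl trifluoromethanesulfonate, CC[Si](CC)(CC)OS(=O)(=O)C(F)(F)F
Why: Silylation of the hindered tertiary alcohol with a silyl triflate and a hindered pyridine base; the ether shields C10–OH from the acidic cycloaddition catalyst and from the later acetylation, and is removed together with the C9 silyl ether.

Step 11
Reactants: 18 potassium (1E,3E)-5-oxopenta-1,3-dien-1-olate (glutaconaldehyde potassium salt)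
Product: 19 (2E,4E)-5-(tert-butyldimethylsilyloxy)penta-2,4-dienal
Conditions: TBSCl, DMF, 0 °C → rt
Reagents that add atoms: tert-butyl(chloro)dimethylsilane, CC(C)(C)[Si](C)(C)Cl
Why: O-Silylation of the delocalised enolate; the all-trans geometry of the anion is kept, which gives the 2E,4E dienal.

Step 12
Reactants: 19 (2E,4E)-5-(tert-butyldimethylsilyloxy)penta-2,4-dienal
Product: 20 tert-butyl[(1E,3E)-hexa-1,3-dien-5-yn-1-yloxy]dimethylsilane
Conditions: Me3SiCHN2, LiN(i-Pr)2, THF, −78 °C → rt
Reagents that add atoms: (trimethylsilyl)diazomethane, C[Si](C)(C)C=[N+]=[N-]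
Why: Colvin homologation: the lithiated silyldiazomethane adds to the aldehyde, Peterson-type elimination gives a diazoalkene that loses N2, and a 1,2-hydrogen shift in the alkylidene carbene gives the terminal alkyne; the aprotic, cold medium spares the silyl dienol ether and the diene geometry.

Step 13
Reactants: 17 2-[(LacTES)methyl]prop-2-enal; 20 tert-butyl[(1E,3E)-hexa-1,3-dien-5-yn-1-yloxy]dimethylsilane
Product: 21 (1S,2S,5S)-2-(tert-butyldimethylsilyloxy)-5-ethynyl-1-[(LacTES)methyl]cyclohex-3-ene-1-carbaldehyde
Conditions: chiral o-tolyl oxazaborolidinium triflimide (from diphenylprolinol, 20 mol %), CH2Cl2, −78 → −40 °C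
Reagents that add atoms: none
Why: Lewis-acid-catalysed Diels–Alder reaction of a 2-substituted acrolein with a 1-silyloxydiene, an established reaction type: the donor oxygen on C9 sends C13 to the CH2 terminus C14 and C9 to C8, the coordinated formyl group is endo so that formyl, C9 silyloxy and C13 ethynyl groups are all cis, and the chiral cation shields one face of the bound enal so that C8 (8S in 21, the centre that is 8R in 29) is set independently of the remote lactone centres.

Step 14
Reactants: 21 (1S,2S,5S)-2-(tert-butyldimethylsilyloxy)-5-ethynyl-1-[(LacTES)methyl]cyclohex-3-ene-1-carbaldehyde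
Product: 23 (1S,2S,5S)-2-(tert-butyldimethylsilyloxy)-5-(1-iodoethenyl)-1-[(LacTES)methyl]cyclohex-3-ene-1-carbaldehyde, via iodoalkenylborane 22 (not isolated)
Conditions: B-iodo-9-BBN, pentane/CH2Cl2, −20 °C; then AcOH, 0 °C
Reagents that add atoms: B-iodo-9-borabicyclo[3.3.1]nonane, IB1C2CCCC1CCC2
Why: Haloboration–protodeboronation: B–I adds cis across the terminal alkyne with iodine on the internal carbon C16, and acetic acid cleaves the alkenyl C–B bond of 22 with retention to give the 2-iodoalkene; the hindered formyl group on quaternary C8 should be complexed only reversibly at −20 °C.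

Step 15
Reactants: 23 (1S,2S,5S)-2-(tert-butyldimethylsilyloxy)-5-(1-iodoethenyl)-1-[(LacTES)methyl]cyclohex-3-ene-1-carbaldehyde
Product: 24 bicyclic alcohol (8R,9S,13S,15S): bicyclo[3.2.1]octene of C8–C16 with C9 OTBS; exo C15 OH; C16=CH2; LacTES-CH2 on C8
Conditions: CrCl2 (6 equiv), NiCl2 (2 mol %), DMF, rt, high dilution
Reagents that add atoms: none
Why: Intramolecular Nozaki–Hiyama–Kishi reaction: zerovalent nickel formed in the flask inserts into the C16–I bond, transmetalation gives an alkenyl species of trivalent chromium that adds only to the aldehyde and closes the two-carbon bridge across the cis-1,3 positions C8 and C13 (five-membered ring); the chromium alkoxide is expected to take the exo position (15S), and either C15 epimer is acceptable because step 16 removes the centre.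

Step 16
Reactants: 24 bicyclic alcohol (8R,9S,13S,15S)
Product: 25 bicyclic enone (8S,9S,13S): as 24 with a C15 ketone conjugated to C16=CH2
Conditions: Dess–Martin periodinane, NaHCO3, CH2Cl2, 0 °C → rt
Reagents that add atoms: none
Why: Dess–Martin oxidation of the secondary allylic alcohol under buffered, non-basic conditions; C9 is still a silyl ether, so C15 becomes the only ketone in the molecule.

Step 17
Reactants: 25 bicyclic enone (8S,9S,13S)
Product: 26 bicyclic alcohol (8R,9S,13S,15R): as 24 with endo C15 OH
Conditions: NaBH4, CeCl3·7H2O, MeOH, −78 °C
Reagents that add atoms: none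
Why: Luche 1,2-reduction: hydride should enter C15 from the exo face, the side of the one-carbon bridge C14, as is usual for ketones on the two-carbon bridge of bicyclo[3.2.1]octanes and reinforced here by the C9 silyl ether under the endo face, which gives the endo alcohol (15R, cis to C9); the lactone is not reduced at −78 °C.

Step 18
Reactants: 26 bicyclic alcohol (8R,9S,13S,15R)
Product: 27 bicyclic acetate (8R,9S,13S,15R): as 26 with C15 OAc
Conditions: Ac2O, DMAP (cat.), pyridine, rt
Reagents that add atoms: acetic anhydride, CC(=O)OC(C)=O
Why: DMAP-catalysed acylation of the secondary allylic alcohol; the C9 and C10 oxygens are silylated, so only C15–OH reacts and its configuration is retained.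

Step 19
Reactants: 27 bicyclic acetate (8R,9S,13S,15R)
Product: 28 diol (8S,9S,13S,15R): as 27 with free C9 and C10 hydroxyls
Conditions: HF·pyridine, pyridine/THF, 0 °C → rt
Reagents that add atoms: none
Why: Fluoride cleavage of both silyl ethers in a buffered acidic medium, in which the C15 acetate should neither hydrolyse nor migrate readily to the neighbouring C9 hydroxyl; the crude diol is oxidised at once.

Step 20
Reactants: 28 diol (8S,9S,13S,15R)
Product: 29 target CNP0172716.1, (4R,5S,6R,8R,10R,13S,15R)-15-acetoxy-10-hydroxy-9-oxo-9,10-secokaura-11,16-dien-19,6-olide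
Conditions: Dess–Martin periodinane, NaHCO3, CH2Cl2, rt
Reagents that add atoms: none
Why: Dess–Martin oxidation of the secondary allylic C9 alcohol gives the enone conjugated with C11=C12; the tertiary alcohol is inert, C8 is quaternary so the β-acetoxy ketone cannot eliminate, and no stereocentre is touched.

## Compound list

1 | butane-1,4-diol | OCCCCO | starting material
2 | 4-(tert-butyldiphenylsilyloxy)butan-1-ol | CC(C)(C)[Si](OCCCCO)(c1ccccc1)c1ccccc1 | intermediate
3 | 4-(tert-butyldiphenylsilyloxy)butanal | CC(C)(C)[Si](OCCCC=O)(c1ccccc1)c1ccccc1 | intermediate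
4 | ethyl 3-oxocyclohex-1-ene-1-carboxylate | CCOC(=O)C1=CC(=O)CCC1 | starting material
5 | trimethylaluminium | C[Al](C)C | starting material
6 | ethyl (1R)-3-[(dimethylalumanyl)oxy]-1-methylcyclohex-2-ene-1-carboxylate (dimethylaluminium enolate) | CCOC(=O)[C@]1(C)CCCC(O[Al](C)C)=C1 | intermediate
7 | lithium trimethyl{[(3R)-3-(ethoxycarbonyl)-3-methylcyclohex-1-en-1-yl]oxy}aluminate | [Li+].CCOC(=O)[C@]1(C)CCCC(O[Al-](C)(C)C)=C1 | intermediate
8 | ethyl (1R)-3-{[chlorobis(η5-cyclopentadienyl)zirconio]oxy}-1-methylcyclohex-2-ene-1-carboxylate (zirconium enolate) | CCOC(=O)[C@]1(C)CCCC(O[Zr](Cl)(C2C=CC=C2)C2C=CC=C2)=C1 | intermediate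
9 | ethyl (1R,2S)-2-[(1R)-4-(tert-butyldiphenylsilyloxy)-1-hydroxybutyl]-1-methyl-3-oxocyclohexane-1-carboxylate | CCOC(=O)[C@]1(C)CCCC(=O)[C@@H]1[C@H](O)CCCO[Si](c1ccccc1)(c1ccccc1)C(C)(C)C | intermediate
10 | (3R,3aS,7aR)-3-[3-(tert-butyldiphenylsilyloxy)propyl]-7a-methylhexahydro-2-benzofuran-1,4-dione | CC(C)(C)[Si](OCCC[C@H]1OC(=O)[C@]2(C)CCCC(=O)[C@H]12)(c1ccccc1)c1ccccc1 | intermediate
11 | (3R,3aS,7aR)-3-[3-(tert-butyldiphenylsilyloxy)propyl]-7a-methyl-4-methylidenehexahydro-2-benzofuran-1(3H)-one | CC(C)(C)[Si](OCCC[C@H]1OC(=O)[C@]2(C)CCCC(=C)[C@H]12)(c1ccccc1)c1ccccc1 | intermediate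
12 | (3R,3aS,4R,7aR)-3-[3-(tert-butyldiphenylsilyloxy)propyl]-4-hydroperoxy-4,7a-dimethylhexahydro-2-benzofuran-1(3H)-one | CC(C)(C)[Si](OCCC[C@H]1OC(=O)[C@]2(C)CCC[C@@](C)(OO)[C@H]12)(c1ccccc1)c1ccccc1 | intermediate
13 | (3R,3aS,4R,7aR)-3-[3-(tert-butyldiphenylsilyloxy)propyl]-4-hydroxy-4,7a-dimethylhexahydro-2-benzofuran-1(3H)-one | CC(C)(C)[Si](OCCC[C@H]1OC(=O)[C@]2(C)CCC[C@@](C)(O)[C@H]12)(c1ccccc1)c1ccccc1 | intermediate
14 | (3R,3aS,4R,7aR)-4-hydroxy-3-(3-hydroxypropyl)-4,7a-dimethylhexahydro-2-benzofuran-1(3H)-one | OCCC[C@H]1OC(=O)[C@]2(C)CCC[C@@](C)(O)[C@H]12 | intermediate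
15 | 3-[(3R,3aS,4R,7aR)-4-hydroxy-4,7a-dimethyl-1-oxooctahydro-2-benzofuran-3-yl]propanal | O=CCC[C@H]1OC(=O)[C@]2(C)CCC[C@@](C)(O)[C@H]12 | intermediate
16 | 2-{[(3R,3aS,4R,7aR)-4-hydroxy-4,7a-dimethyl-1-oxooctahydro-2-benzofuran-3-yl]methyl}prop-2-enal | C=C(C=O)C[C@H]1OC(=O)[C@]2(C)CCC[C@@](C)(O)[C@H]12 | intermediate
17 | 2-{[(3R,3aS,4R,7aR)-4,7a-dimethyl-1-oxo-4-(triethylsilyloxy)octahydro-2-benzofuran-3-yl]methyl}prop-2-enal | C=C(C=O)C[C@H]1OC(=O)[C@]2(C)CCC[C@@](C)(O[Si](CC)(CC)CC)[C@H]12 | intermediate
18 | potassium (1E,3E)-5-oxopenta-1,3-dien-1-olate (glutaconaldehyde potassium salt) | [K+].[O-]/C=C/C=C/C=O | starting material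
19 | (2E,4E)-5-(tert-butyldimethylsilyloxy)penta-2,4-dienal | CC(C)(C)[Si](C)(C)O/C=C/C=C/C=O | intermediate
20 | tert-butyl[(1E,3E)-hexa-1,3-dien-5-yn-1-yloxy]dimethylsilane | CC(C)(C)[Si](C)(C)O/C=C/C=C/C#C | intermediate
21 | (1S,2S,5S)-2-(tert-butyldimethylsilyloxy)-5-ethynyl-1-[(LacTES)methyl]cyclohex-3-ene-1-carbaldehyde | C#C[C@@H]1C=C[C@H](O[Si](C)(C)C(C)(C)C)[C@@](C[C@H]2OC(=O)[C@]3(C)CCC[C@@](C)(O[Si](CC)(CC)CC)[C@H]23)(C1)C=O | intermediate
22 | (1S,2S,5S)-5-[(Z)-2-(9-borabicyclo[3.3.1]nonan-9-yl)-1-iodoethenyl]-2-(tert-butyldimethylsilyloxy)-1-[(LacTES)methyl]cyclohex-3-ene-1-carbaldehyde | I/C(=C\B4C5CCCC4CCC5)[C@@H]1C=C[C@H](O[Si](C)(C)C(C)(C)C)[C@@](C[C@H]2OC(=O)[C@]3(C)CCC[C@@](C)(O[Si](CC)(CC)CC)[C@H]23)(C1)C=O | intermediate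
23 | (1S,2S,5S)-2-(tert-butyldimethylsilyloxy)-5-(1-iodoethenyl)-1-[(LacTES)methyl]cyclohex-3-ene-1-carbaldehyde | C=C(I)[C@@H]1C=C[C@H](O[Si](C)(C)C(C)(C)C)[C@@](C[C@H]2OC(=O)[C@]3(C)CCC[C@@](C)(O[Si](CC)(CC)CC)[C@H]23)(C1)C=O | intermediate
24 | bicyclic alcohol (8R,9S,13S,15S), exo C15 hydroxyl, C9 OTBS, C10 OTES | C=C1[C@@H]2C=C[C@H](O[Si](C)(C)C(C)(C)C)[C@@](C[C@H]3OC(=O)[C@]4(C)CCC[C@@](C)(O[Si](CC)(CC)CC)[C@H]34)(C2)[C@H]1O | intermediate
25 | bicyclic C15 enone (8S,9S,13S), C9 OTBS, C10 OTES | C=C1[C@@H]2C=C[C@H](O[Si](C)(C)C(C)(C)C)[C@@](C[C@H]3OC(=O)[C@]4(C)CCC[C@@](C)(O[Si](CC)(CC)CC)[C@H]34)(C2)C1=O | intermediate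
26 | bicyclic alcohol (8R,9S,13S,15R), endo C15 hydroxyl, C9 OTBS, C10 OTES | C=C1[C@@H]2C=C[C@H](O[Si](C)(C)C(C)(C)C)[C@@](C[C@H]3OC(=O)[C@]4(C)CCC[C@@](C)(O[Si](CC)(CC)CC)[C@H]34)(C2)[C@@H]1O | intermediate
27 | bicyclic acetate (8R,9S,13S,15R), C9 OTBS, C10 OTES | C=C1[C@@H]2C=C[C@H](O[Si](C)(C)C(C)(C)C)[C@@](C[C@H]3OC(=O)[C@]4(C)CCC[C@@](C)(O[Si](CC)(CC)CC)[C@H]34)(C2)[C@@H]1OC(C)=O | intermediate
28 | diol (8S,9S,13S,15R): 15-acetate with free C9 and C10 hydroxyls | C=C1[C@@H]2C=C[C@H](O)[C@@](C[C@H]3OC(=O)[C@]4(C)CCC[C@@](C)(O)[C@H]34)(C2)[C@@H]1OC(C)=O | intermediate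
29 | CNP0172716.1, (4R,5S,6R,8R,10R,13S,15R)-15-acetoxy-10-hydroxy-9-oxo-9,10-secokaura-11,16-dien-19,6-olide | C=C1[C@@H]2C=CC(=O)[C@@](C[C@H]3OC(=O)[C@]4(C)CCC[C@@](C)(O)[C@H]34)(C2)[C@@H]1OC(C)=O | target

## Step count and least certain steps

Total: 20 steps. Longest linear sequence: 18 steps (steps 1–10 and 13–20); the dienyne branch (steps 11–12) joins at step 13.

**Step 3 (key step).** The most likely failure is incomplete hand-over of the enolate from aluminium to zirconium. Residual methylaluminium species would then methylate aldehyde 3, or an aluminium-bound enolate would react through a chair transition state with anti selectivity. Face selectivity at C5 may also erode, because methyl and ester on C4 differ little in size. The fallback replaces the one-flask exchange by an isolated, aluminium-free enolate precursor. It sets out from 4 and 5: the same copper-catalysed addition is quenched with Et3SiOTf to give ethyl (1R)-1-methyl-3-(triethylsilyloxy)cyclohex-2-ene-1-carboxylate F1. MeLi in THF then cleaves the Si–O bond to the lithium enolate F2, Cp2ZrCl2 converts it into 8, and addition of 3 at −78 °C returns to the route at 9.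

**Step 13.** Two processes threaten this step. The silyl dienol ether may be lost by protodesilylation, or the reaction may stall after a Mukaiyama–Michael addition, under the strongly acidic catalyst. The catalyst may also fail to override the bias of the bulky α-substituent, giving poor facial selectivity at C8. The fallback changes the source of stereocontrol from the reagent to the substrate. It sets out from 17 and 20, which are combined with the achiral, mild lanthanide Lewis acid Eu(fod)3 (or simply by heating), conditions that silyl dienol ethers tolerate. The C8 epimers are then separated by chromatography, and the route is rejoined at 21; the loss is taken at the convergent stage. It makes no compound outside the list (F0).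

**Step 14.** The Lewis-acidic haloborane may attack the aldehyde or cleave a silyl ether before or instead of adding to the alkyne. The fallback avoids the alkenyl iodide altogether and changes the polarity of the ring closure. It sets out from 21: SmI2 with HMPA and t-BuOH in THF generates the C15 ketyl, which adds 5-exo-dig to C16, and the alkenyl radical is reduced and protonated. This gives the bicyclic alcohol and returns to the route at 24 (any 15R epimer formed is 26; step 16 removes the centre in either case). It makes no compound outside the list (F0).

**Step 6.** Capture of the planar C10 radical by O2 is an early, weakly discriminating event and may show poor facial selectivity. The fallback uses polar instead of radical chemistry and sets out from ketone 10: the methylcerium reagent from MeLi and CeCl3 at −78 °C adds to C10 and returns directly to 13. A nucleophile places carbon on the face it attacks, so this addition is complementary: it should give the 10R carbinol in exactly the case in which the hydration favours the wrong face. It makes no compound outside the list (F0).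

**Step 17.** Hydride may be delivered from the endo face, which the sp2 carbons C11 and C12 leave fairly open, giving back the 15S alcohol. The fallback sets C15 during C–C bond formation instead of by reduction. It sets out from 23: if the endo side is the open one, the bulky chromium alkoxide of step 15 occupies it, and the ring closure itself delivers the 15R alcohol. The route is then rejoined at 26, and steps 16 and 17 are omitted. It makes no compound outside the list (F0).

## Further compounds

F1 | step 3 | ethyl (1R)-1-methyl-3-(triethylsilyloxy)cyclohex-2-ene-1-carboxylate | CCOC(=O)[C@]1(C)CCCC(O[Si](CC)(CC)CC)=C1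
F2 | step 3 | lithium (3R)-3-(ethoxycarbonyl)-3-methylcyclohex-1-en-1-olate | [Li+].CCOC(=O)[C@]1(C)CCCC([O-])=C1
F0 | step 13 | none | none
F0 | step 14 | none | none
F0 | step 6 | none | none
F0 | step 17 | none | none
A1 | alternative 1 | 15-deoxy skeleton of the target (C15 is CH2) | C=C1[C@@H]2C=CC(=O)[C@@](C[C@H]3OC(=O)[C@]4(C)CCC[C@@](C)(O)[C@H]34)(C2)C1
A2 | alternative 1 | bicyclo[2.2.2]octan-9-one C13 mesylate with C16 bonded to C12 and C16=C17H2 | C=C1C[C@]2(C[C@H]3OC(=O)[C@]4(C)CCC[C@@](C)(O)[C@H]34)C[C@@H](OS(C)(=O)=O)[C@H]1CC2=O
A3 | alternative 2 | methyl 7-(tert-butyldimethylsilyloxy)-6-methylidene-2-oxobicyclo[3.2.1]octane-1-carboxylate | C=C1[C@@H]2CCC(=O)[C@@](C(=O)OC)(C2)[C@@H]1O[Si](C)(C)C(C)(C)C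
A4 | alternative 2 | methyl 2-[(1S)-1-(tert-butyldimethylsilyloxy)prop-2-yn-1-yl]-3-oxohept-6-enoate | C#C[C@@H](O[Si](C)(C)C(C)(C)C)C(C(=O)OC)C(=O)CCC=C
A5 | alternative 3 | cyclohexene adduct with C8 formyl, C9 tert-butyldimethylsilyloxy, C13 (trimethylsilyl)ethynyl and C10 trimethylsilyloxy groups | C[Si](C)(C)C#C[C@@H]1C=C[C@H](O[Si](C)(C)C(C)(C)C)[C@@](C[C@H]2OC(=O)[C@]3(C)CCC[C@@](C)(O[Si](C)(C)C)[C@H]23)(C1)C=O
A6 | alternative 3 | 2-{[(3R,3aS,4R,7aR)-4,7a-dimethyl-1-oxo-4-(trimethylsilyloxy)octahydro-2-benzofuran-3-yl]methyl}prop-2-enal | C=C(C=O)C[C@H]1OC(=O)[C@]2(C)CCC[C@@](C)(O[Si](C)(C)C)[C@H]12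
A7 | alternative 3 | tert-butyldimethyl{[(1E,3E)-6-(trimethylsilyl)hexa-1,3-dien-5-yn-1-yl]oxy}silane | C[Si](C)(C)C#C/C=C/C=C/O[Si](C)(C)C(C)(C)C
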